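## Structural features

The target is a (2S)-flavanone. Aromatic ring A is fused through C4a–C8a to the dihydropyranone ring C, and ring B, a 3-hydroxy-4-methoxyphenyl group, is attached at C2. Ring A carries methoxy groups at C5 and C7 and a prenyl (3-methylbut-2-enyl) chain at C8, wedged between O1 and the C7 methoxy group; only C6 bears hydrogen. C2 is the only stereocentre, so no neighbouring centre can relay its configuration and it has to be set by a reagent. Three groups are fragile:

- C2 is the β-carbon of a β-aryloxy ketone, so base (and hot acid) opens ring C to the 2′-hydroxychalcone and reclosure racemises.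
- The prenyl alkene is open to acid, electrophilic oxidants, metathesis and hydrometalation catalysts.
- The ring B phenol is nucleophilic and oxidisable.

The real difficulty is to create C2 enantioselectively next to a di-ortho-substituted aryl oxygen, and then to bring the ketone to C4 without opening ring C or touching the prenyl group. The key step uses the fact that C2 is a secondary benzylic carbon bonded to O1 of ring A and to C1′ of ring B: it is the branched product of attack of the ring A aryloxide on a cinnamyl electrophile built from ring B. The CIP order O > C1′ > C3 > H holds in both the allyl ether and the flavanone, so the S ether maps onto the 2S ketone; the structures of both fragments and of the ether were checked and need no correction.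

## Logic of the disconnections

**18 ⇒ 17.** The O–Si bond at O3′ is cut. The ring B phenol must be masked because it would compete as a nucleophile in the fragment union and be oxidised later. A triisopropylsilyl ether is preferred to a smaller silyl ether because an aryloxide and methoxide are present in step 9 and a basic oxidative work-up follows in step 11. Demand on the forward step: the cleavage must be non-basic, since 17 and 18 open to chalcones by E1cB.

**17 ⇒ 16 ⇒ 14.** The C4–O bond is cut, first at the ketone level and then at the alcohol level, back to the C3=C4 alkene. Ring C arrives from metathesis without oxygen, so oxygen has to be added at C4 afterwards. A direct palladium Wacker oxidation of 14 would be one step shorter. It is kept in reserve because two known regiochemical trends of that reaction oppose each other here (see step 11 under the least certain steps), and a C3 ketone would make C2–H acidic. Catalysed hydroboration puts the metal on the benzylic carbon and runs under neutral, non-oxidising conditions. Demand: boron at C4, prenyl and C2 untouched.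

**14 ⇒ 13.** The C3=C4 bond is cut. This opens ring C to an acyclic ether with one stereocentre and two terminal vinyl groups. Demand: six-ring closure must outrun any engagement of the prenyl alkene, and the double bond must not migrate toward C2.

**13 ⇒ 12 (from 6) + 11.** The O1–C2 bond is cut. This is the fragment union and the only stereogenic step; it divides the molecule into two achiral halves of similar size. Demand: attack at the aryl-bearing allyl terminus, one enantioface, and O- rather than C-allylation of a hindered, electron-rich aryloxide.

**6 ⇒ 5 ⇒ 4 ⇒ 3 ⇒ 1 + 2.** Cut in turn: the exocyclic C=C at C4a (olefination of the aldehyde), the side-chain C=C (cross-metathesis), the C8–CH2 bond (moved to O–CH2 by a [3,3] shift), and the O–allyl bond. Ring A comes complete from 1, and the sigmatropic shift can only reach the one free ortho carbon, so regiochemistry at C8 is not in question. Demand: cross-metathesis before the vinyl group exists, and 6 made last and used fresh.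

**11 ⇒ 10 ⇒ 9 ⇒ 8 ⇒ 7.** Cut in turn: the carbonate C–O bond, the ester C–O bond (reduction level), the Cα=Cβ bond (olefination) and O–Si. Demand: E geometry of the alkene and neutral conditions for the aryl silyl ether.

## Other disconnections considered

**Alternative 1:** The cut is through ring A itself (C7–C8, C4a–C8a, C6–C7), so that the benzene ring is built with the prenyl chain already attached.
- Forward key step: heating 3-methoxycyclobut-2-en-1-one A2 with the siloxyalkyne A3. The cyclobutenone opens to a vinylketene, which adds [2+2] to the ynol ether; four-electron opening and six-electron closure give 5-methoxy-2-prenyl-3-(triisopropylsilyloxy)phenol A1, with the free hydroxyl at the future C7 and the silyl ether at the future O1.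
- In its favour: the prenyl group and three differentiated oxygens are placed with full regiocontrol in one pericyclic cascade, with no allyl transfer and no metathesis.
- Against it here: the ring A pattern is already sold as 1, whereas A2 and A3 each need several steps. A1 still lacks C4, ring C and the stereocentre, and acylation would have to choose between C4a and C6.
- Comparison: on regiocontrol at C8 it is the equal of the chosen plan. On differentiation of O7 from O1 it is better, though the target, with the same methyl group on O5 and O7, does not need this. On step economy it is worse, and it leaves the question of C2 unanswered.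

**Alternative 2:** The cut is C4–C4a.
- Forward key step: bromine–lithium exchange with tert-butyllithium on the bromoarene A5, a (3S)-β-aryloxy Weinreb amide. The aryllithium attacks the amide carbonyl and closes ring C, giving the 3′-O-methoxymethyl flavanone A4.
- In its favour: the ketone appears at C4 at the right oxidation level with no regiochemical question. The chelated tetrahedral intermediate keeps the base-sensitive flavanone masked until quench, and no metathesis catalyst meets the prenyl group.
- Against it here: the α-protons of A5 are acidic, and deprotonation by the alkyllithium or the aryllithium would expel the aryloxide by E1cB, losing both the union and the stereocentre. A5 also requires a hexasubstituted bromophenol and an enantioselective C2–O bond to a hindered phenol, so the hardest bond is only moved. The final acetal cleavage needs acid.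
- Comparison: both plans create C2 as an ether before ring C closes, and are equal on that point. Ring closure to the ketone is one step there against three here, so the alternative is better on that point. The chosen plan sets C2 catalytically from achiral fragments and is shorter overall up to the cyclisation precursor.

**Alternative 3:** The cut is C2–C1′.
- Forward key step: Pd(OCOCF3)2 with an enantiopure tert-butyl pyridine-oxazoline ligand transfers the aryl group of the boronic acid A8 to C2 of 5,7-dimethoxy-8-prenylchromone A7. Aryl–palladium insertion and protonation of the palladium enolate give the 3′-O-silyl flavanone A6.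
- In its favour: it is the most convergent plan. Bond, stereocentre and ketone arrive in one catalytic step, and only desilylation follows.
- Against it here: A7 is a vinylogous ester deactivated by two methoxy donors, with the C5 methoxy group peri to the carbonyl. The electron-rich boronic acid is prone to protodeboronation, the cationic divalent palladium may engage the prenyl alkene, and the ligand enantiomer must be matched to the 2S series.
- Comparison: on step count and on freedom from redox adjustment it is better than the chosen plan. On mechanism, both rest on reagent control with a substrate-specific uncertainty (acceptor reactivity there, nucleophile hindrance here). The chosen plan has the advantage that C2 is first made as a non-enolisable ether. Alternative 3 is used below as the fallback for the key step.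

Key step: step 9

Assumption: the (Sa,Sc,Sc) enantiomer of the phosphoramidite is taken to give the S ether, by analogy with the usual sense of induction of this catalyst family with aryl-substituted allyl carbonates and heteroatom nucleophiles; if a model reaction shows the opposite sense, the (Ra,Rc,Rc) ligand is used and nothing else changes.

## Route

Step 1
Reactants: 1 2-hydroxy-4,6-dimethoxybenzaldehyde; 2 allyl bromide
Product: 3 2-(allyloxy)-4,6-dimethoxybenzaldehyde
Conditions: K2CO3, DMF, 25 → 50 °C
Reagents that add atoms: none
Why: Williamson ether synthesis; the hydrogen-bonded phenol is the only acidic site and its potassium salt is alkylated at oxygen by the primary allylic bromide in a polar aprotic solvent.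

Step 2
Reactants: 3 2-(allyloxy)-4,6-dimethoxybenzaldehyde
Product: 4 3-allyl-2-hydroxy-4,6-dimethoxybenzaldehyde
Conditions: N,N-diethylaniline, 195 °C, argon
Reagents that add atoms: none
Why: Aromatic Claisen rearrangement; the [3,3] shift delivers the allyl group to C3, the only free ortho carbon, and tautomerisation to the chelated salicylaldehyde makes it irreversible. An allyl ether is used because the shift inverts the allyl unit, so a prenyl ether would give the 1,1-dimethylallyl isomer.

Step 3
Reactants: 4 3-allyl-2-hydroxy-4,6-dimethoxybenzaldehyde
Product: 5 2-hydroxy-4,6-dimethoxy-3-(3-methylbut-2-en-1-yl)benzaldehyde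
Conditions: second-generation Grubbs catalyst (H2IMes)(PCy3)Cl2Ru=CHPh (3 mol%), 2-methyl-2-butene/CH2Cl2, 40 °C, sealed tube
Reagents that add atoms: 2-methyl-2-butene, CC=C(C)C
Why: Olefin cross-metathesis; the terminal alkene exchanges its methylene for an isopropylidene unit from the excess trisubstituted alkene and the trisubstituted product does not react further. Phenol and aldehyde are tolerated by the ruthenium carbene.

Step 4
Reactants: 5 2-hydroxy-4,6-dimethoxy-3-(3-methylbut-2-en-1-yl)benzaldehyde
Product: 6 3,5-dimethoxy-2-(3-methylbut-2-en-1-yl)-6-vinylphenol
Conditions: Ph3PCH3Br, KOtBu (3 equiv each), THF, 0 → 25 °C; pH 7 buffer; used at once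
Reagents that add atoms: methyltriphenylphosphonium bromide, C[P+](c1ccccc1)(c1ccccc1)c1ccccc1.[Br-]
Why: Wittig methylenation; the first equivalent of base forms the aryloxide and the excess non-stabilised ylide still attacks the hindered aldehyde. Neutral work-up and immediate use limit oligomerisation of the electron-rich vinylphenol through its quinone methide form.

Step 5
Reactants: 7 isovanillin (3-hydroxy-4-methoxybenzaldehyde)
Product: 8 4-methoxy-3-(triisopropylsilyloxy)benzaldehyde
Conditions: i-Pr3SiCl, imidazole, DMF, 25 °C
Reagents that add atoms: triisopropylsilyl chloride, CC(C)[Si](Cl)(C(C)C)C(C)C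
Why: Silylation of a phenol with a silyl chloride and imidazole; the bulky triisopropylsilyl ether should survive the aryloxide and methoxide of step 9 and the perborate work-up of step 11.

Step 6
Reactants: 8 4-methoxy-3-(triisopropylsilyloxy)benzaldehyde
Product: 9 ethyl (E)-3-[4-methoxy-3-(triisopropylsilyloxy)phenyl]prop-2-enoate
Conditions: Ph3P=CHCO2Et, toluene, 80 °C
Reagents that add atoms: ethyl (triphenylphosphoranylidene)acetate, CCOC(=O)C=P(c1ccccc1)(c1ccccc1)c1ccccc1
Why: Wittig reaction with a stabilised ylide, which gives the E enoate under neutral conditions that leave the aryl silyl ether alone.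

Step 7
Reactants: 9 ethyl (E)-3-[4-methoxy-3-(triisopropylsilyloxy)phenyl]prop-2-enoate
Product: 10 (E)-3-[4-methoxy-3-(triisopropylsilyloxy)phenyl]prop-2-en-1-ol
Conditions: i-Bu2AlH (2.2 equiv), CH2Cl2, −78 °C; aq. potassium sodium tartrate
Reagents that add atoms: none
Why: 1,2-Reduction of an α,β-unsaturated ester by i-Bu2AlH at low temperature gives the allylic alcohol without conjugate reduction or loss of the silyl group.

Step 8
Reactants: 10 (E)-3-[4-methoxy-3-(triisopropylsilyloxy)phenyl]prop-2-en-1-ol
Product: 11 (E)-3-[4-methoxy-3-(triisopropylsilyloxy)phenyl]allyl methyl carbonate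
Conditions: ClCO2Me, pyridine, CH2Cl2, 0 °C
Reagents that add atoms: methyl chloroformate, COC(=O)Cl
Why: Acylation of a primary alcohol with a chloroformate; the methyl carbonate is the usual leaving group for iridium allylic substitution because it loses CO2 and releases methoxide in the flask.

Step 9
Reactants: 6 3,5-dimethoxy-2-(3-methylbut-2-en-1-yl)-6-vinylphenol; 11 (E)-3-[4-methoxy-3-(triisopropylsilyloxy)phenyl]allyl methyl carbonate
Product: 13 (S)-1-[4-methoxy-3-(triisopropylsilyloxy)phenyl]allyl 3,5-dimethoxy-2-(3-methylbut-2-en-1-yl)-6-vinylphenyl ether, via lithium aryloxide 12 (not isolated)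
Conditions: 6, n-BuLi, THF, −78 → 0 °C; then 11, [Ir(cod)Cl]2 (2 mol%), (Sa,Sc,Sc)-O,O′-(1,1′-binaphthyl-2,2′-diyl) N,N-bis(1-phenylethyl)phosphoramidite (4 mol%; pre-activated with n-PrNH2, THF, 50 °C, volatiles removed), THF, 25 °C
Reagents that add atoms: n-butyllithium, [Li]CCCC (lithium in 12 only; 13 holds atoms of 6 and 11 alone)
Why: Iridium-catalysed enantioselective allylic etherification of an alkali aryloxide with a cinnamyl carbonate, a known reaction type that includes 2-vinylphenoxides as nucleophiles. [Ir(cod)Cl]2, the phosphoramidite and propylamine give a cyclometalated complex of monovalent iridium; oxidative addition of 11, with loss of methyl carbonate (then CO2 and methoxide), forms an allyl complex of trivalent iridium, and 12 attacks the aryl-bearing terminus from the face away from the metal, forming O1–C2 and releasing monovalent iridium. No ring is closed. The new stereocentre C2 is controlled by the chiral iridacycle alone, which holds the allyl ligand in one orientation and leaves one enantioface of the benzylic terminus open; the S configuration is expected with the (Sa,Sc,Sc) ligand. Three selectivities are needed: branched over linear, which the iridacycle favours and the 4-methoxy group of ring B reinforces by stabilising positive charge at the benzylic terminus; O- over C-allylation, favoured by the lithium counter-ion in THF and by kinetic control; and preservation of the ee, helped because the hindered, electron-rich aryloxide in 13 is a poor leaving group for re-ionisation and the reaction is stopped once 11 is consumed. The prenyl and vinyl groups and the silyl ether are spectators, and C2 at this stage is an ether with no carbonyl β to it, so the chalcone pathway of racemisation does not yet exist.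

Step 10
Reactants: 13 (S)-1-[4-methoxy-3-(triisopropylsilyloxy)phenyl]allyl 3,5-dimethoxy-2-(3-methylbut-2-en-1-yl)-6-vinylphenyl ether
Product: 14 (2S)-5,7-dimethoxy-2-[4-methoxy-3-(triisopropylsilyloxy)phenyl]-8-(3-methylbut-2-en-1-yl)-2H-chromene
Conditions: second-generation Grubbs catalyst (H2IMes)(PCy3)Cl2Ru=CHPh (5 mol%), 1,4-benzoquinone (10 mol%), CH2Cl2 (0.01 M), 25 → 40 °C, dark
Reagents that add atoms: none
Why: Ring-closing metathesis of a styrene with an allyl ether, a standard entry to 2H-chromenes; six-ring closure between two monosubstituted alkenes with loss of ethene should be far faster than any reaction of the trisubstituted prenyl alkene, which could only close a seven-membered ring. Benzoquinone suppresses ruthenium hydride–mediated migration of the double bond toward C2, exclusion of light avoids electrocyclic opening of the chromene, and C2 itself is not touched.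

Step 11
Reactants: 14 (2S)-5,7-dimethoxy-2-[4-methoxy-3-(triisopropylsilyloxy)phenyl]-8-(3-methylbut-2-en-1-yl)-2H-chromene
Product: 16 (2S)-5,7-dimethoxy-2-[4-methoxy-3-(triisopropylsilyloxy)phenyl]-8-(3-methylbut-2-en-1-yl)chroman-4-ol (both C4 epimers), via catechol boronate 15 (not isolated)
Conditions: [Rh(cod)2]BF4 (2 mol%), Ph2P(CH2)4PPh2 (2.2 mol%), catecholborane, THF, −20 → 25 °C; then NaBO3·4H2O, THF/H2O, 25 °C
Reagents that add atoms: catecholborane, B1Oc2ccccc2O1 (boron and catecholate in 15 only); sodium perborate tetrahydrate, [Na+].[O-]B1OO1.O.O.O.O (oxygen at C4 of 16)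
Why: Rhodium-catalysed hydroboration of a vinylarene with catecholborane places rhodium, and then boron, on the benzylic carbon C4 through an η3-benzyl intermediate, a regiochemistry known for 2H-chromenes; the trisubstituted prenyl alkene is not hydroborated under catalysis at or below room temperature. Perborate oxidises the C–B bond with retention; the configuration at C4 is of no consequence and C2 is not involved.

Step 12
Reactants: 16 (2S)-5,7-dimethoxy-2-[4-methoxy-3-(triisopropylsilyloxy)phenyl]-8-(3-methylbut-2-en-1-yl)chroman-4-ol
Product: 17 (2S)-5,7-dimethoxy-2-[4-methoxy-3-(triisopropylsilyloxy)phenyl]-8-(3-methylbut-2-en-1-yl)chroman-4-one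
Conditions: (n-Pr4N)RuO4 (5 mol%), N-methylmorpholine N-oxide, 4 Å molecular sieves, CH2Cl2, 25 °C
Reagents that add atoms: none
Why: Ley–Griffith oxidation of a secondary benzylic alcohol under neutral, anhydrous conditions, chosen because a 5,7-dimethoxyflavan-4-ol ionises easily with acid; the alkene, the silyl ether and C2 are inert to it.

Step 13
Reactants: 17 (2S)-5,7-dimethoxy-2-[4-methoxy-3-(triisopropylsilyloxy)phenyl]-8-(3-methylbut-2-en-1-yl)chroman-4-one
Product: 18 (2S)-2-(3-hydroxy-4-methoxyphenyl)-5,7-dimethoxy-8-(3-methylbut-2-en-1-yl)chroman-4-one
Conditions: Bu4NF, AcOH (1:1), THF, 0 °C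
Reagents that add atoms: none
Why: Fluoride cleavage of an aryl silyl ether; acetic acid buffers the fluoride and protonates the liberated phenoxide, so the β-aryloxy ketone should not open to the chalcone and C2 should keep its configuration.

## Compound list

1 | 2-hydroxy-4,6-dimethoxybenzaldehyde | COc1cc(O)c(C=O)c(OC)c1 | starting material
2 | allyl bromide | C=CCBr | starting material
3 | 2-(allyloxy)-4,6-dimethoxybenzaldehyde | COc1cc(OCC=C)c(C=O)c(OC)c1 | intermediate
4 | 3-allyl-2-hydroxy-4,6-dimethoxybenzaldehyde | COc1cc(OC)c(CC=C)c(O)c1C=O | intermediate
5 | 2-hydroxy-4,6-dimethoxy-3-(3-methylbut-2-en-1-yl)benzaldehyde | COc1cc(OC)c(CC=C(C)C)c(O)c1C=O | intermediate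
6 | 3,5-dimethoxy-2-(3-methylbut-2-en-1-yl)-6-vinylphenol | C=Cc1c(OC)cc(OC)c(CC=C(C)C)c1O | intermediate
7 | isovanillin (3-hydroxy-4-methoxybenzaldehyde) | COc1ccc(C=O)cc1O | starting material
8 | 4-methoxy-3-(triisopropylsilyloxy)benzaldehyde | COc1ccc(C=O)cc1O[Si](C(C)C)(C(C)C)C(C)C | intermediate
9 | ethyl (E)-3-[4-methoxy-3-(triisopropylsilyloxy)phenyl]prop-2-enoate | CCOC(=O)/C=C/c1ccc(OC)c(O[Si](C(C)C)(C(C)C)C(C)C)c1 | intermediate
10 | (E)-3-[4-methoxy-3-(triisopropylsilyloxy)phenyl]prop-2-en-1-ol | OC/C=C/c1ccc(OC)c(O[Si](C(C)C)(C(C)C)C(C)C)c1 | intermediate
11 | (E)-3-[4-methoxy-3-(triisopropylsilyloxy)phenyl]allyl methyl carbonate | COC(=O)OC/C=C/c1ccc(OC)c(O[Si](C(C)C)(C(C)C)C(C)C)c1 | intermediate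
12 | lithium 3,5-dimethoxy-2-(3-methylbut-2-en-1-yl)-6-vinylphenoxide | [Li+].[O-]c1c(C=C)c(OC)cc(OC)c1CC=C(C)C | intermediate (not isolated)
13 | (S)-1-[4-methoxy-3-(triisopropylsilyloxy)phenyl]allyl 3,5-dimethoxy-2-(3-methylbut-2-en-1-yl)-6-vinylphenyl ether | COc1ccc([C@H](C=C)Oc2c(C=C)c(OC)cc(OC)c2CC=C(C)C)cc1O[Si](C(C)C)(C(C)C)C(C)C | intermediate
14 | (2S)-5,7-dimethoxy-2-[4-methoxy-3-(triisopropylsilyloxy)phenyl]-8-(3-methylbut-2-en-1-yl)-2H-chromene | COc1ccc([C@@H]2C=Cc3c(OC)cc(OC)c(CC=C(C)C)c3O2)cc1O[Si](C(C)C)(C(C)C)C(C)C | intermediate
15 | 2-{(2S)-5,7-dimethoxy-2-[4-methoxy-3-(triisopropylsilyloxy)phenyl]-8-(3-methylbut-2-en-1-yl)chroman-4-yl}-1,3,2-benzodioxaborole (both C4 epimers) | COc1ccc([C@@H]2CC(B3Oc4ccccc4O3)c3c(OC)cc(OC)c(CC=C(C)C)c3O2)cc1O[Si](C(C)C)(C(C)C)C(C)C | intermediate (not isolated)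
16 | (2S)-5,7-dimethoxy-2-[4-methoxy-3-(triisopropylsilyloxy)phenyl]-8-(3-methylbut-2-en-1-yl)chroman-4-ol (both C4 epimers) | COc1ccc([C@@H]2CC(O)c3c(OC)cc(OC)c(CC=C(C)C)c3O2)cc1O[Si](C(C)C)(C(C)C)C(C)C | intermediate
17 | (2S)-5,7-dimethoxy-2-[4-methoxy-3-(triisopropylsilyloxy)phenyl]-8-(3-methylbut-2-en-1-yl)chroman-4-one | COc1ccc([C@@H]2CC(=O)c3c(OC)cc(OC)c(CC=C(C)C)c3O2)cc1O[Si](C(C)C)(C(C)C)C(C)C | intermediate
18 | (2S)-2-(3-hydroxy-4-methoxyphenyl)-5,7-dimethoxy-8-(3-methylbut-2-en-1-yl)chroman-4-one | COc1ccc([C@@H]2CC(=O)c3c(OC)cc(OC)c(CC=C(C)C)c3O2)cc1O | target

## Step count and least certain steps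

Total: 13 steps. Longest linear sequence: 9 steps (steps 1–4 then 9–13, or steps 5–8 then 9–13).

**Step 9 (key step).** Most likely to go wrong:
- attack at the unsubstituted allyl terminus, or C-allylation at the ring carbon para to the aryloxide oxygen, because 12 is di-ortho-substituted and very electron-rich;
- erosion of ee by catalyst-mediated re-ionisation of the electron-rich branched ether.

Fallback, setting out from 5 and re-joining at 18: the C–O allylation is given up and C2 is made by enantioselective conjugate arylation. Addition of excess ethynylmagnesium bromide to 5 gives 1-[2-hydroxy-4,6-dimethoxy-3-(3-methylbut-2-en-1-yl)phenyl]prop-2-yn-1-ol F1. Oxidation with MnO2 gives the ynone 1-[2-hydroxy-4,6-dimethoxy-3-(3-methylbut-2-en-1-yl)phenyl]prop-2-yn-1-one F2. With K2CO3 in acetone the phenol adds in the six-endo conjugate mode to give 5,7-dimethoxy-8-(3-methylbut-2-en-1-yl)chromen-4-one F3. Commercial 3-hydroxy-4-methoxyphenylboronic acid is then added to F3 with Pd(OCOCF3)2 and the enantiomer of the tert-butyl pyridine-oxazoline ligand that leads to the 2S series, in aqueous 1,2-dichloroethane. This should give 18 directly, provided the free phenol is tolerated in this aqueous medium.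

**Step 11.** Most likely to go wrong:
- delivery of boron to C3 instead of C4, because the two ortho substituents at C4a weaken the η3-benzyl stabilisation that directs rhodium to C4;
- reversible rhodium hydride insertion moving the double bond toward C2.

Fallback, setting out from 14 and re-joining at 17: Tsuji–Wacker oxidation with PdCl2 (10 mol%), CuCl and O2 in DMF/H2O at 25 °C. Its regiochemistry is governed by a different factor, attack of water at the carbon that best bears positive charge. C4 is that carbon, conjugated to the trioxygenated ring and remote from the electron-withdrawing C2–O bond, and the prenyl alkene is inert. The weakness of this fallback is the preference of palladium for a benzylic position, which is the same factor whose loss would have caused the failure of step 11, so the two methods are complementary.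

**Step 4.** Most likely to go wrong:
- acid- or radical-induced oligomerisation of the electron-rich vinylphenol through its quinone methide form during isolation;
- incomplete olefination of the deactivated aryloxide aldehyde.

Fallback, setting out from 5 and 11 and re-joining at 13: the order of olefination and etherification is reversed so that the vinylphenol is never made. The lithium salt of 5 is used as the nucleophile under the conditions of step 9 to give (S)-2-{1-[4-methoxy-3-(triisopropylsilyloxy)phenyl]allyloxy}-4,6-dimethoxy-3-(3-methylbut-2-en-1-yl)benzaldehyde F4. Its aldehyde, now without an ortho aryloxide, is methylenated with methylenetriphenylphosphorane to give 13.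

**Step 13.** Most likely to go wrong: partial racemisation by fluoride- or phenoxide-induced E1cB opening of ring C and reclosure.

Fallback, setting out from 16 and re-joining at 18: the silyl group is removed before the ketone exists. Bu4NF in THF converts 16 to (2S)-2-(3-hydroxy-4-methoxyphenyl)-5,7-dimethoxy-8-(3-methylbut-2-en-1-yl)chroman-4-ol F5, which has no base-labile stereocentre. Activated MnO2 in CH2Cl2 then oxidises the benzylic alcohol in the presence of the phenol to give 18.

## Further compounds

F1 | step 9 | 1-[2-hydroxy-4,6-dimethoxy-3-(3-methylbut-2-en-1-yl)phenyl]prop-2-yn-1-ol (racemic) | COc1cc(OC)c(CC=C(C)C)c(O)c1C(O)C#C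
F2 | step 9 | 1-[2-hydroxy-4,6-dimethoxy-3-(3-methylbut-2-en-1-yl)phenyl]prop-2-yn-1-one | COc1cc(OC)c(CC=C(C)C)c(O)c1C(=O)C#C
F3 | step 9 | 5,7-dimethoxy-8-(3-methylbut-2-en-1-yl)chromen-4-one | COc1cc(OC)c2c(c1CC=C(C)C)OC=CC2=O
F0 | step 11 | none | none
F4 | step 4 | (S)-2-{1-[4-methoxy-3-(triisopropylsilyloxy)phenyl]allyloxy}-4,6-dimethoxy-3-(3-methylbut-2-en-1-yl)benzaldehyde | COc1ccc([C@H](C=C)Oc2c(C=O)c(OC)cc(OC)c2CC=C(C)C)cc1O[Si](C(C)C)(C(C)C)C(C)C
F5 | step 13 | (2S)-2-(3-hydroxy-4-methoxyphenyl)-5,7-dimethoxy-8-(3-methylbut-2-en-1-yl)chroman-4-ol (both C4 epimers) | COc1ccc([C@@H]2CC(O)c3c(OC)cc(OC)c(CC=C(C)C)c3O2)cc1O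
A1 | alternative 1 | 5-methoxy-2-(3-methylbut-2-en-1-yl)-3-(triisopropylsilyloxy)phenol | COc1cc(O)c(CC=C(C)C)c(O[Si](C(C)C)(C(C)C)C(C)C)c1
A2 | alternative 1 | 3-methoxycyclobut-2-en-1-one | COC1=CC(=O)C1
A3 | alternative 1 | triisopropyl[(5-methylhex-4-en-1-yn-1-yl)oxy]silane | CC(C)=CCC#CO[Si](C(C)C)(C(C)C)C(C)C
A4 | alternative 2 | (2S)-5,7-dimethoxy-2-[4-methoxy-3-(methoxymethoxy)phenyl]-8-(3-methylbut-2-en-1-yl)chroman-4-one | COc1ccc([C@@H]2CC(=O)c3c(OC)cc(OC)c(CC=C(C)C)c3O2)cc1OCOC
A5 | alternative 2 | (3S)-3-[2-bromo-3,5-dimethoxy-6-(3-methylbut-2-en-1-yl)phenoxy]-N-methoxy-3-[4-methoxy-3-(methoxymethoxy)phenyl]-N-methylpropanamide | CON(C)C(=O)C[C@H](Oc1c(Br)c(OC)cc(OC)c1CC=C(C)C)c1ccc(OC)c(OCOC)c1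
A6 | alternative 3 | (2S)-2-[3-(tert-butyldimethylsilyloxy)-4-methoxyphenyl]-5,7-dimethoxy-8-(3-methylbut-2-en-1-yl)chroman-4-one | COc1ccc([C@@H]2CC(=O)c3c(OC)cc(OC)c(CC=C(C)C)c3O2)cc1O[Si](C)(C)C(C)(C)C
A7 | alternative 3 | 5,7-dimethoxy-8-(3-methylbut-2-en-1-yl)chromen-4-one | COc1cc(OC)c2c(c1CC=C(C)C)OC=CC2=O
A8 | alternative 3 | [3-(tert-butyldimethylsilyloxy)-4-methoxyphenyl]boronic acid | COc1ccc(B(O)O)cc1O[Si](C)(C)C(C)(C)C
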